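**Plan**

- Locants (azulene skeleton): five-membered ring C1(O-angeloyl)–C2H2–C3(OH)(i-Pr)–C3a–C8a(CH3); seven-membered ring C3a–C4(O-aroyl)–C5–C6(CH3)=C7–C8–C8a.
- Cuts: the two ester C–O bonds; C1–C2, made as the C1=C2 bond of a cyclopent-2-enone by ring-closing metathesis; C6=C7 (ring-closing metathesis); C3a–C8a (dianionic Ireland–Claisen rearrangement); the ester C–O bond of the Claisen substrate; C5–C6 (epoxide opening).
- Enabling feature: C1 and C2 sit between the quaternary C8a and the C3 carbinol of the five-membered ring. The C1–O/C3–O 1,3-dioxygen pattern lets this bond arise as an enone alkene, from the vinyl group that the Claisen step leaves on C8a and an acryloyl group on C3a. The enone then holds both oxygens and the isopropyl site in latent form.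
- Forward: ester 7 is joined from 4 and 6; the Claisen step makes C3a–C8a; the seven-membered ring closes first and the five-membered ring second; then isopropyl addition with oxidative transposition, reduction, epoxidation, hydride opening and the two acylations.
- Stereochemistry: C4 from epoxy ester 5; C3a and C8a from the chelated chair Claisen (anti to the C4 substituent, E-alkene); C1 by hydride attack anti to the angular methyl; C3 by hydroxyl-directed epoxidation and hydride opening; the Z-alkene from angelic acid.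

Key step: step 8

Remark: 1 and 5 are taken as purchasable (5 is otherwise one ring closure from commercial ethyl (R)-4-chloro-3-hydroxybutanoate); locants in names and text are those of the azulene skeleton of the target.

**Route**

Step 1
Reactants: 1 pent-1-en-4-yne
Product: 4 (2E)-3-methylhexa-2,5-dien-1-ol, via alkenylalane 2 (not isolated), via lithium alanate 3 (not isolated)
Conditions: Me3Al, Cp2ZrCl2 (cat.), CH2Cl2, 0 °C to rt; n-BuLi, THF/hexane, −78 °C; (CH2O)n, −78 °C to rt; aq. HCl
Reagents that add atoms: trimethylaluminium C[Al](C)C; formaldehyde (as paraformaldehyde) C=O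
Why: Zirconium-catalysed carboalumination adds methyl and aluminium syn across the terminal alkyne (methyl to the internal carbon), and hydroxymethylation of the alanate with formaldehyde goes with retention, so the (E)-trisubstituted alkene is fixed while the isolated vinyl group stays inert.

Step 2
Reactants: 5 ethyl [(2R)-oxiran-2-yl]acetate
Product: 6 ethyl (3S)-3-hydroxy-5-methylhex-5-enoate
Conditions: CH2=C(CH3)MgBr, CuI (cat.), THF, −40 to −20 °C; aq. HCl
Reagents that add atoms: isopropenylmagnesium bromide CC(=C)[Mg]Br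
Why: Copper-catalysed Grignard opening of the epoxide at its unsubstituted carbon (SN2) outruns attack on the ester at low temperature, and the carbinol stereocentre (C4 of the target) is carried over unchanged from 5.

Step 3
Reactants: 4 (2E)-3-methylhexa-2,5-dien-1-ol; 6 ethyl (3S)-3-hydroxy-5-methylhex-5-enoate
Product: 7 (2E)-3-methylhexa-2,5-dien-1-yl (3S)-3-hydroxy-5-methylhex-5-enoate
Conditions: Ti(OEt)4 (cat.), toluene, 100 °C, EtOH distilled off
Reagents that add atoms: none
Why: Titanate-catalysed transesterification is neutral and tolerates the free β-hydroxyl, removal of ethanol drives the equilibrium, and no stereocentre is touched.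

Step 4
Reactants: 7 (2E)-3-methylhexa-2,5-dien-1-yl (3S)-3-hydroxy-5-methylhex-5-enoate
Product: 9 (2S,3S)-3-ethenyl-2-[(1S)-1-hydroxy-3-methylbut-3-en-1-yl]-3-methylhex-5-enoic acid, via dilithium dianion 8 (not isolated)
Conditions: LDA (2.3 equiv), THF, −78 °C; then rt to 50 °C; aq. HCl
Reagents that add atoms: none
Why: Dianionic Ireland–Claisen rearrangement, in which the lithium-chelated alkoxide–enolate 8 has a fixed enolate geometry, the allyl unit is delivered through a chair transition state to the enolate face anti to the 2-methylallyl-bearing carbinol substituent (the sense of the Fráter–Seebach alkylation) to set C3a, and the (E)-alkene with its methyl pseudo-axial sets the quaternary C8a.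

Step 5
Reactants: 9 (2S,3S)-3-ethenyl-2-[(1S)-1-hydroxy-3-methylbut-3-en-1-yl]-3-methylhex-5-enoic acid
Product: 11 (2S,3S)-2-[(1S)-1-[(tert-butyldimethylsilyl)oxy]-3-methylbut-3-en-1-yl]-3-ethenyl-3-methylhex-5-enoic acid, via silyl ester 10 (not isolated)
Conditions: TBSOTf (2.5 equiv), 2,6-lutidine, CH2Cl2, 0 °C; then AcOH/THF/H2O, rt
Reagents that add atoms: tert-butyldimethylsilyl triflate CC(C)(C)[Si](C)(C)OS(=O)(=O)C(F)(F)F
Why: Silylation of the hindered secondary alcohol with the silyl triflate, followed by selective mild acid hydrolysis of the silyl ester formed alongside, gives a C4 silyl ether that should survive the organometallic, oxidative and hydride steps to come.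

Step 6
Reactants: 11 (2S,3S)-2-[(1S)-1-[(tert-butyldimethylsilyl)oxy]-3-methylbut-3-en-1-yl]-3-ethenyl-3-methylhex-5-enoic acid
Product: 12 (1S,2S,7S)-7-[(tert-butyldimethylsilyl)oxy]-2-ethenyl-2,5-dimethylcyclohept-4-ene-1-carboxylic acid
Conditions: second-generation Grubbs catalyst (5 mol%), CH2Cl2 (5 mM), 40 °C
Reagents that add atoms: none
Why: Ring-closing metathesis of the allyl and 2-methylallyl groups gives the cycloheptene with the trisubstituted C6=C7 alkene, since the carbene formed first on the unhindered allyl group can close only to the seven-membered ring while the vinyl group on the quaternary carbon initiates slowly and is kept for step 8.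

Step 7
Reactants: 12 (1S,2S,7S)-7-[(tert-butyldimethylsilyl)oxy]-2-ethenyl-2,5-dimethylcyclohept-4-ene-1-carboxylic acid
Product: 14 1-[(1S,2S,7S)-7-[(tert-butyldimethylsilyl)oxy]-2-ethenyl-2,5-dimethylcyclohept-4-en-1-yl]prop-2-en-1-one, via acid chloride 13 (not isolated)
Conditions: 1-chloro-N,N,2-trimethylprop-1-en-1-amine, CH2Cl2, 0 °C to rt; then CH2=CHSnBu3, Pd(PPh3)4 (5 mol%), toluene, 60 °C
Reagents that add atoms: tributyl(ethenyl)stannane C=C[Sn](CCCC)(CCCC)CCCC
Why: The acid chloride, formed under neutral conditions, undergoes palladium-catalysed Stille coupling with the vinylstannane to give the vinyl ketone without base, so C3a (α to the carbonyl, β to the silyl ether) is neither epimerised nor eliminated.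

Step 8
Reactants: 14 1-[(1S,2S,7S)-7-[(tert-butyldimethylsilyl)oxy]-2-ethenyl-2,5-dimethylcyclohept-4-en-1-yl]prop-2-en-1-one
Product: 15 (3aS,4S,8aS)-4-[(tert-butyldimethylsilyl)oxy]-6,8a-dimethyl-4,5,8,8a-tetrahydroazulen-3(3aH)-one
Conditions: second-generation Hoveyda–Grubbs catalyst (5–10 mol%), toluene (2 mM), 80 °C, argon sparge
Reagents that add atoms: none
Why: Ring-closing olefin metathesis: the ruthenium alkylidene loads onto one terminal alkene of the hepta-1,6-dien-3-one unit, and [2+2] cycloaddition and cycloreversion through a ruthenacyclobutane join C1 to C2 with loss of ethene. The closest known reaction type is the ring-closing metathesis of vinyl ketones that carry a second vinyl group on a quaternary γ-carbon, which gives 4,4-disubstituted cyclopent-2-enones. The five-membered ring closes as a cyclopentenone with the new C1=C2 bond endocyclic, and it is trans-fused to the cycloheptene because the vinyl and acryloyl groups are trans on C8a and C3a. No stereocentre is formed, and C3a should keep its configuration because the conditions are neutral. The step needs chemoselectivity among three alkenes: the trisubstituted ring alkene C6=C7 is inert to the catalyst, and high dilution with removal of ethene favours closure over cross metathesis.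

Step 9
Reactants: 15 (3aS,4S,8aS)-4-[(tert-butyldimethylsilyl)oxy]-6,8a-dimethyl-4,5,8,8a-tetrahydroazulen-3(3aH)-one
Product: 16 (3S,3aS,4S,8aS)-4-[(tert-butyldimethylsilyl)oxy]-6,8a-dimethyl-3-(propan-2-yl)-3,3a,4,5,8,8a-hexahydroazulen-3-ol
Conditions: i-PrMgCl, CeCl3 (anhydrous), THF, −78 to −40 °C; then H2O
Reagents that add atoms: isopropylmagnesium chloride CC(C)[Mg]Cl
Why: The organocerium reagent adds 1,2 to the enone without enolisation, from the face anti to the angular methyl, and the configuration of the new carbinol is of no consequence because step 10 removes it.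

Step 10
Reactants: 16 (3S,3aS,4S,8aS)-4-[(tert-butyldimethylsilyl)oxy]-6,8a-dimethyl-3-(propan-2-yl)-3,3a,4,5,8,8a-hexahydroazulen-3-ol
Product: 17 (3aS,4S,8aR)-4-[(tert-butyldimethylsilyl)oxy]-6,8a-dimethyl-3-(propan-2-yl)-4,5,8,8a-tetrahydroazulen-1(3aH)-one
Conditions: pyridinium chlorochromate [C5H5NH][CrO3Cl] (3 equiv), 4 Å molecular sieves, CH2Cl2, rt
Reagents that add atoms: none
Why: Babler–Dauben oxidative transposition, in which the chromate ester of the tertiary allylic alcohol undergoes a [3,3] shift to C1 and is oxidised there, gives the 3-isopropyl enone with the carbonyl at C1.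

Step 11
Reactants: 17 (3aS,4S,8aR)-4-[(tert-butyldimethylsilyl)oxy]-6,8a-dimethyl-3-(propan-2-yl)-4,5,8,8a-tetrahydroazulen-1(3aH)-one
Product: 18 (1R,3aS,4S,8aR)-4-[(tert-butyldimethylsilyl)oxy]-6,8a-dimethyl-3-(propan-2-yl)-1,3a,4,5,8,8a-hexahydroazulen-1-ol
Conditions: NaBH4, CeCl3·7H2O, MeOH, −40 °C
Reagents that add atoms: none
Why: Luche 1,2-reduction, in which hydride attacks the C1 carbonyl from the face anti to the pseudo-axial angular methyl on C8a of the trans-fused bicycle (as in the reduction of 17-oxo steroids), so the new hydroxyl is cis to that methyl (1R).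

Step 12
Reactants: 18 (1R,3aS,4S,8aR)-4-[(tert-butyldimethylsilyl)oxy]-6,8a-dimethyl-3-(propan-2-yl)-1,3a,4,5,8,8a-hexahydroazulen-1-ol
Product: 19 2,3-epoxide of 18 with the oxirane oxygen cis to the C1 hydroxyl and the C8a methyl
Conditions: VO(acac)2 (5 mol%), t-BuOOH (1.5 equiv), CH2Cl2, 0 °C to rt
Reagents that add atoms: tert-butyl hydroperoxide CC(C)(C)OO
Why: Vanadium-catalysed hydroxyl-directed epoxidation delivers oxygen to the C2=C3 alkene on the face of the C1 hydroxyl, which sets the C3 oxygen cis to it, and leaves the remote C6=C7 alkene untouched.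

Step 13
Reactants: 19 2,3-epoxide of 18
Product: 20 (1R,3R,3aS,4S,8aR)-4-[(tert-butyldimethylsilyl)oxy]-6,8a-dimethyl-3-(propan-2-yl)-1,2,3,3a,4,5,8,8a-octahydroazulene-1,3-diol
Conditions: LiAlH4, THF, 0 to 50 °C; then H2O
Reagents that add atoms: none
Why: Hydride opens the trisubstituted epoxide by SN2 at the secondary C2 (the fully substituted C3 is not attacked), which leaves the tertiary C3 hydroxyl with its configuration and gives the cis-1,3-diol.

Step 14
Reactants: 20 (1R,3R,3aS,4S,8aR)-4-[(tert-butyldimethylsilyl)oxy]-6,8a-dimethyl-3-(propan-2-yl)-1,2,3,3a,4,5,8,8a-octahydroazulene-1,3-diol; 21 angelic acid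
Product: 23 (1R,3R,3aS,4S,8aR)-4-[(tert-butyldimethylsilyl)oxy]-3-hydroxy-6,8a-dimethyl-3-(propan-2-yl)-1,2,3,3a,4,5,8,8a-octahydroazulen-1-yl (2Z)-2-methylbut-2-enoate, via mixed anhydride 22 (not isolated)
Conditions: 21, 2,4,6-Cl3C6H2COCl, Et3N, toluene, rt; then 20, toluene, 75 °C
Reagents that add atoms: none
Why: Yamaguchi esterification through the mixed anhydride acylates the secondary C1 hydroxyl and not the tertiary C3 hydroxyl, and without a nucleophilic catalyst the (Z)-geometry of the angeloyl group should be kept.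

Step 15
Reactants: 23 the C4 silyl ether C1 angelate
Product: 24 (1R,3R,3aS,4S,8aR)-3,4-dihydroxy-6,8a-dimethyl-3-(propan-2-yl)-1,2,3,3a,4,5,8,8a-octahydroazulen-1-yl (2Z)-2-methylbut-2-enoate
Conditions: HF·pyridine, pyridine/THF, 0 °C to rt
Reagents that add atoms: none
Why: Fluoride cleavage of the secondary silyl ether under buffered, weakly acidic conditions leaves the angelate, the tertiary alcohol and both alkenes untouched.

Step 16
Reactants: 24 the C3,C4-diol C1 angelate; 25 4-(acetyloxy)benzoyl chloride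
Product: 26 (1R,3R,3aS,4S,8aR)-4-{[4-(acetyloxy)benzoyl]oxy}-3-hydroxy-6,8a-dimethyl-3-(propan-2-yl)-1,2,3,3a,4,5,8,8a-octahydroazulen-1-yl (2Z)-2-methylbut-2-enoate
Conditions: 25 (1.5 equiv), pyridine, DMAP (cat.), CH2Cl2, 0 °C to rt
Reagents that add atoms: none
Why: Acylation of the secondary C4 hydroxyl with the aroyl chloride under nucleophilic catalysis, in which the tertiary C3 hydroxyl does not react and the phenol stays masked as its acetate.

Step 17
Reactants: 26 the aryl acetate diester
Product: 27 (1R,3R,3aS,4S,8aR)-3-hydroxy-4-[(4-hydroxybenzoyl)oxy]-6,8a-dimethyl-3-(propan-2-yl)-1,2,3,3a,4,5,8,8a-octahydroazulen-1-yl (2Z)-2-methylbut-2-enoate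
Conditions: pyrrolidine (2 equiv), CH2Cl2, 0 °C
Reagents that add atoms: none
Why: Aminolysis cleaves the aryl acetate, a far better acyl donor than the two alkyl esters, and frees the phenol chemoselectively.

**Compound list**

1 | pent-1-en-4-yne | C#CCC=C | starting material
2 | dimethyl[(1E)-2-methylpenta-1,4-dien-1-yl]alane | C[Al](C)/C=C(\C)CC=C | intermediate (not isolated)
3 | lithium butyl(dimethyl)[(1E)-2-methylpenta-1,4-dien-1-yl]alanate | [Li+].CCCC[Al-](C)(C)/C=C(\C)CC=C | intermediate (not isolated)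
4 | (2E)-3-methylhexa-2,5-dien-1-ol | OC/C=C(\C)CC=C | intermediate
5 | ethyl [(2R)-oxiran-2-yl]acetate | CCOC(=O)C[C@@H]1CO1 | starting material
6 | ethyl (3S)-3-hydroxy-5-methylhex-5-enoate | CCOC(=O)C[C@@H](O)CC(C)=C | intermediate
7 | (2E)-3-methylhexa-2,5-dien-1-yl (3S)-3-hydroxy-5-methylhex-5-enoate | C=C(C)C[C@H](O)CC(=O)OC/C=C(\C)CC=C | intermediate
8 | dilithium alkoxide–enolate of 7 (enolate oxygen cis to the carbinol carbon) | [Li+].[Li+].C=C(C)C[C@H]([O-])/C=C(\[O-])OC/C=C(\C)CC=C | intermediate (not isolated)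
9 | (2S,3S)-3-ethenyl-2-[(1S)-1-hydroxy-3-methylbut-3-en-1-yl]-3-methylhex-5-enoic acid | OC(=O)[C@@H]([C@](C)(C=C)CC=C)[C@@H](O)CC(C)=C | intermediate
10 | tert-butyldimethylsilyl ester of 11 | CC(C)(C)[Si](C)(C)OC(=O)[C@@H]([C@](C)(C=C)CC=C)[C@@H](O[Si](C)(C)C(C)(C)C)CC(C)=C | intermediate (not isolated)
11 | (2S,3S)-2-[(1S)-1-[(tert-butyldimethylsilyl)oxy]-3-methylbut-3-en-1-yl]-3-ethenyl-3-methylhex-5-enoic acid | OC(=O)[C@@H]([C@](C)(C=C)CC=C)[C@@H](O[Si](C)(C)C(C)(C)C)CC(C)=C | intermediate
12 | (1S,2S,7S)-7-[(tert-butyldimethylsilyl)oxy]-2-ethenyl-2,5-dimethylcyclohept-4-ene-1-carboxylic acid | OC(=O)[C@H]1[C@](C)(C=C)CC=C(C)C[C@@H]1O[Si](C)(C)C(C)(C)C | intermediate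
13 | (1S,2S,7S)-7-[(tert-butyldimethylsilyl)oxy]-2-ethenyl-2,5-dimethylcyclohept-4-ene-1-carbonyl chloride | ClC(=O)[C@H]1[C@](C)(C=C)CC=C(C)C[C@@H]1O[Si](C)(C)C(C)(C)C | intermediate (not isolated)
14 | 1-[(1S,2S,7S)-7-[(tert-butyldimethylsilyl)oxy]-2-ethenyl-2,5-dimethylcyclohept-4-en-1-yl]prop-2-en-1-one | C=CC(=O)[C@H]1[C@](C)(C=C)CC=C(C)C[C@@H]1O[Si](C)(C)C(C)(C)C | intermediate
15 | (3aS,4S,8aS)-4-[(tert-butyldimethylsilyl)oxy]-6,8a-dimethyl-4,5,8,8a-tetrahydroazulen-3(3aH)-one | O=C1C=C[C@]2(C)CC=C(C)C[C@H](O[Si](C)(C)C(C)(C)C)[C@@H]12 | intermediate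
16 | (3S,3aS,4S,8aS)-4-[(tert-butyldimethylsilyl)oxy]-6,8a-dimethyl-3-(propan-2-yl)-3,3a,4,5,8,8a-hexahydroazulen-3-ol | CC(C)[C@]1(O)C=C[C@]2(C)CC=C(C)C[C@H](O[Si](C)(C)C(C)(C)C)[C@@H]12 | intermediate
17 | (3aS,4S,8aR)-4-[(tert-butyldimethylsilyl)oxy]-6,8a-dimethyl-3-(propan-2-yl)-4,5,8,8a-tetrahydroazulen-1(3aH)-one | CC(C)C1=CC(=O)[C@]2(C)CC=C(C)C[C@H](O[Si](C)(C)C(C)(C)C)[C@@H]12 | intermediate
18 | (1R,3aS,4S,8aR)-4-[(tert-butyldimethylsilyl)oxy]-6,8a-dimethyl-3-(propan-2-yl)-1,3a,4,5,8,8a-hexahydroazulen-1-ol | CC(C)C1=C[C@@H](O)[C@]2(C)CC=C(C)C[C@H](O[Si](C)(C)C(C)(C)C)[C@@H]12 | intermediate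
19 | 2,3-epoxide of 18, oxirane oxygen cis to the C1 hydroxyl and the C8a methyl | CC(C)[C@]12O[C@H]1[C@@H](O)[C@]3(C)CC=C(C)C[C@H](O[Si](C)(C)C(C)(C)C)[C@@H]23 | intermediate
20 | (1R,3R,3aS,4S,8aR)-4-[(tert-butyldimethylsilyl)oxy]-6,8a-dimethyl-3-(propan-2-yl)-1,2,3,3a,4,5,8,8a-octahydroazulene-1,3-diol | O[C@@H]1C[C@@](O)(C(C)C)[C@@H]2[C@@H](O[Si](C)(C)C(C)(C)C)CC(C)=CC[C@]21C | intermediate
21 | angelic acid, (2Z)-2-methylbut-2-enoic acid | C/C=C(/C)C(=O)O | starting material
22 | (2Z)-2-methylbut-2-enoic 2,4,6-trichlorobenzoic anhydride | C/C=C(/C)C(=O)OC(=O)c1c(Cl)cc(Cl)cc1Cl | intermediate (not isolated)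
23 | (1R,3R,3aS,4S,8aR)-4-[(tert-butyldimethylsilyl)oxy]-3-hydroxy-6,8a-dimethyl-3-(propan-2-yl)-1,2,3,3a,4,5,8,8a-octahydroazulen-1-yl (2Z)-2-methylbut-2-enoate | C/C=C(/C)C(=O)O[C@@H]1C[C@@](O)(C(C)C)[C@@H]2[C@@H](O[Si](C)(C)C(C)(C)C)CC(C)=CC[C@]21C | intermediate
24 | (1R,3R,3aS,4S,8aR)-3,4-dihydroxy-6,8a-dimethyl-3-(propan-2-yl)-1,2,3,3a,4,5,8,8a-octahydroazulen-1-yl (2Z)-2-methylbut-2-enoate | C/C=C(/C)C(=O)O[C@@H]1C[C@@](O)(C(C)C)[C@@H]2[C@@H](O)CC(C)=CC[C@]21C | intermediate
25 | 4-(acetyloxy)benzoyl chloride | CC(=O)Oc1ccc(cc1)C(Cl)=O | starting material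
26 | (1R,3R,3aS,4S,8aR)-4-{[4-(acetyloxy)benzoyl]oxy}-3-hydroxy-6,8a-dimethyl-3-(propan-2-yl)-1,2,3,3a,4,5,8,8a-octahydroazulen-1-yl (2Z)-2-methylbut-2-enoate | C/C=C(/C)C(=O)O[C@@H]1C[C@@](O)(C(C)C)[C@@H]2[C@@H](OC(=O)c3ccc(OC(C)=O)cc3)CC(C)=CC[C@]21C | intermediate
27 | (1R,3R,3aS,4S,8aR)-3-hydroxy-4-[(4-hydroxybenzoyl)oxy]-6,8a-dimethyl-3-(propan-2-yl)-1,2,3,3a,4,5,8,8a-octahydroazulen-1-yl (2Z)-2-methylbut-2-enoate | C/C=C(/C)C(=O)O[C@@H]1C[C@@](O)(C(C)C)[C@@H]2[C@@H](OC(=O)c3ccc(O)cc3)CC(C)=CC[C@]21C | target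

**Count**

Total steps: 17. Longest linear sequence: 16 (steps 2 to 17 from 5, or steps 1 and 3 to 17 from 1).

**Steps most likely to fail**

Step 4. The diastereoselectivity may erode through a boat transition state or loss of lithium chelation, and the ester enolate may fragment to a ketene on warming. Fallback from 7: silylation (TBSOTf, 2,6-lutidine) gives (2E)-3-methylhexa-2,5-dien-1-yl (3S)-3-[(tert-butyldimethylsilyl)oxy]-5-methylhex-5-enoate F1. LDA and Me3SiCl in THF/DMPU at −78 °C give the (Z)-silyl ketene acetal F2. This rearranges between rt and 60 °C as a neutral Ireland–Claisen substrate, under 1,2-induction from the silyloxy stereocentre, to the trimethylsilyl ester F3. Aqueous work-up gives 11, where the route is rejoined (steps 4 and 5 are replaced).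

Step 8. Initiation at the hindered vinyl group on the quaternary carbon may be slow, and the catalyst may decay on the electron-poor enone, so that cross-metathesis oligomers form. Fallback from 14: 1,2-addition of i-PrMgCl/CeCl3 to the acyclic vinyl ketone gives the divinyl carbinol 3-[(1S,2S,7S)-7-[(tert-butyldimethylsilyl)oxy]-2-ethenyl-2,5-dimethylcyclohept-4-en-1-yl]-4-methylpent-1-en-3-ol F4 as both carbinol epimers. Ring-closing metathesis of this electron-rich 1,6-dien-3-ol then gives 16 together with its C3 epimer F5. Both are oxidised under the conditions of step 10 to 17, where the route is rejoined.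

Step 14. The angeloyl group may isomerise from Z to E during activation, and acylation of the hindered C1 hydroxyl next to the quaternary carbon may be slow. Fallback from 20: esterification with 2-[bis(2,2,2-trifluoroethoxy)phosphoryl]propanoic acid (DCC, DMAP) gives the C1 phosphonopropanoate F6. Still–Gennari olefination with acetaldehyde (KHMDS, 18-crown-6, THF, −78 °C) builds the (Z)-2-methylbut-2-enoate on the substrate and gives 23, where the route is rejoined.

**Further compounds**

F1 | step 4 | (2E)-3-methylhexa-2,5-dien-1-yl (3S)-3-[(tert-butyldimethylsilyl)oxy]-5-methylhex-5-enoate | C=C(C)C[C@H](O[Si](C)(C)C(C)(C)C)CC(=O)OC/C=C(\C)CC=C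
F2 | step 4 | (Z)-trimethylsilyl ketene acetal of F1 | C=C(C)C[C@H](O[Si](C)(C)C(C)(C)C)/C=C(\O[Si](C)(C)C)OC/C=C(\C)CC=C
F3 | step 4 | trimethylsilyl ester of 11 | C[Si](C)(C)OC(=O)[C@@H]([C@](C)(C=C)CC=C)[C@@H](O[Si](C)(C)C(C)(C)C)CC(C)=C
F4 | step 8 | 3-[(1S,2S,7S)-7-[(tert-butyldimethylsilyl)oxy]-2-ethenyl-2,5-dimethylcyclohept-4-en-1-yl]-4-methylpent-1-en-3-ol (both carbinol epimers) | CC(C)C(O)(C=C)[C@H]1[C@](C)(C=C)CC=C(C)C[C@@H]1O[Si](C)(C)C(C)(C)C
F5 | step 8 | (3R,3aS,4S,8aS)-4-[(tert-butyldimethylsilyl)oxy]-6,8a-dimethyl-3-(propan-2-yl)-3,3a,4,5,8,8a-hexahydroazulen-3-ol (C3 epimer of 16) | CC(C)[C@@]1(O)C=C[C@]2(C)CC=C(C)C[C@H](O[Si](C)(C)C(C)(C)C)[C@@H]12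
F6 | step 14 | C1 ester of 20 with 2-[bis(2,2,2-trifluoroethoxy)phosphoryl]propanoic acid (both epimers at the phosphonate carbon) | CC(C(=O)O[C@@H]1C[C@@](O)(C(C)C)[C@@H]2[C@@H](O[Si](C)(C)C(C)(C)C)CC(C)=CC[C@]21C)P(=O)(OCC(F)(F)F)OCC(F)(F)F
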